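**Retrosynthetic overview**
1. Last step: hydrogenolysis of all 14 benzyl ethers of the protected hexamer 29.
2. The five diaryl ether C–O bonds are cut one at a time from the F end. Each is made by Cu-catalysed O-arylation of a hindered phenol with an aryl bromide activated by a para-formyl group (rings B, D, E, F) or an ortho-formyl group (ring C).
3. After each union the formyl group becomes the next phenol by Baeyer–Villiger/Dakin oxidation, so one cycle (couple, oxidise) is repeated five times.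
4. Building blocks: phenol 6 from phloroglucinol (Vilsmeier C-formylation, an intermolecular enol + iminium, Mannich-type C–C bond formation; then benzylation and Dakin oxidation); bromoaldehyde 9 from 4-bromo-2,6-difluorobenzaldehyde; bromoaldehyde 14 from 5-bromo-1,2,3-trimethoxybenzene (Rieche formylation).
5. No ring is constructed: all six benzene rings come from the starting materials and are joined in the order A, B, C, D, E, F.

Assumption: the target has no stereocentre and no hindered axis (it is achiral), so no stereochemistry has to be set; all compounds are achiral except the non-isolated, racemic 11.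

Ring labels: A = 2,4,6-trioxygenated end ring, B, C = central pentaoxygenated ring, D, E, F = 3,4,5-trioxygenated end ring. Bn = benzyl.

**Route**

Step 1
Reactants: 1 phloroglucinol (benzene-1,3,5-triol)
Product: 3 2,4,6-trihydroxybenzaldehyde, via iminium chloride 2 (not isolated)
Conditions: POCl3 (1.1 equiv), DMF (1.2 equiv), EtOAc, 0 °C → rt; then H2O, 60 °C
Reagents that add atoms: N,N-dimethylformamide, CN(C)C=O (formyl carbon); water, O (carbonyl oxygen)
Why: Vilsmeier–Haack formylation, in which the enol-type ring carbon of phloroglucinol adds to the chloroiminium ion (a Mannich-type enol + iminium C–C bond formation) and the iminium salt is hydrolysed; the three ring positions are equivalent and the iminium group deactivates the ring against a second formylation.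

Step 2
Reactants: 3 2,4,6-trihydroxybenzaldehyde
Product: 4 2,4,6-tris(benzyloxy)benzaldehyde
Conditions: BnBr (3.6 equiv), K2CO3 (4 equiv), DMF, 60 °C, N2
Reagents that add atoms: benzyl bromide, BrCc1ccccc1
Why: Williamson etherification (SN2) of the three phenoxides; the formyl group lowers ring nucleophilicity enough to suppress the C-benzylation that plagues phloroglucinol itself.

Step 3
Reactants: 4 2,4,6-tris(benzyloxy)benzaldehyde
Product: 6 2,4,6-tris(benzyloxy)phenol, via aryl formate 5 (not isolated)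
Conditions: mCPBA (1.3 equiv), CH2Cl2, 0 °C → rt; Na2S2O3 wash; then K2CO3 (cat.), MeOH/THF, 0 °C, Ar
Reagents that add atoms: meta-chloroperoxybenzoic acid, OOC(=O)c1cccc(Cl)c1
Why: Baeyer–Villiger (Dakin-type) oxidation, where the very electron-rich aryl group migrates in the Criegee adduct to give the aryl formate, which base-catalysed methanolysis cleaves to the phenol.

Step 4
Reactants: 7 4-bromo-2,6-difluorobenzaldehyde
Product: 9 2,6-bis(benzyloxy)-4-bromobenzaldehyde, via monobenzyl ether 8 (not isolated)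
Conditions: BnOH (2.3 equiv), NaH (2.2 equiv), THF, 0 °C; then 7, 0 → 50 °C
Reagents that add atoms: benzyl alcohol, OCc1ccccc1
Why: Double SNAr (addition–elimination through Meisenheimer adducts) at the two fluorides ortho to the formyl group; fluoride is far more labile than the para-bromide, which is kept.

Step 5
Reactants: 10 5-bromo-1,2,3-trimethoxybenzene
Product: 12 6-bromo-2,3,4-trimethoxybenzaldehyde, via α-chloro ether 11 (not isolated)
Conditions: Cl2CHOMe (1.5 equiv), TiCl4 (2 equiv), CH2Cl2, −10 → 0 °C; then ice/1 M HCl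
Reagents that add atoms: dichloromethyl methyl ether, COC(Cl)Cl (formyl carbon); water, O (carbonyl oxygen)
Why: Rieche formylation (Friedel–Crafts type); the only free ring positions (C4 and C6) are equivalent and activated by an ortho- and a para-methoxy group, so the regiochemistry is unambiguous.

Step 6
Reactants: 12 6-bromo-2,3,4-trimethoxybenzaldehyde
Product: 13 6-bromo-2,3,4-trihydroxybenzaldehyde
Conditions: BBr3 (4 equiv), CH2Cl2, −78 °C → rt; then H2O, 0 °C
Reagents that add atoms: none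
Why: Lewis-acid O-demethylation (bromide attacks the methyl group of the boron-complexed ether), which the aryl bromide and aldehyde tolerate.

Step 7
Reactants: 13 6-bromo-2,3,4-trihydroxybenzaldehyde
Product: 14 6-bromo-2,3,4-tris(benzyloxy)benzaldehyde
Conditions: BnBr (3.6 equiv), K2CO3 (4 equiv), DMF, 50 °C, Ar
Reagents that add atoms: benzyl bromide, BrCc1ccccc1
Why: Williamson etherification of the three phenoxides under exclusion of air, since the pyrogallol trianion is oxidation-sensitive.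

Step 8
Reactants: 6 2,4,6-tris(benzyloxy)phenol; 9 2,6-bis(benzyloxy)-4-bromobenzaldehyde
Product: 15 AB aldehyde [2,6-bis(benzyloxy)-4-(2,4,6-tris(benzyloxy)phenoxy)benzaldehyde]
Conditions: CuI (10 mol %), picolinic acid (20 mol %), K3PO4 (2 equiv), DMSO, 90 °C, Ar
Reagents that add atoms: none
Why: Ullmann-type Cu-catalysed O-arylation, in which the hindered, electron-rich phenoxide meets an unhindered C–Br bond activated by the para-formyl group, the best-matched pairing for this catalyst.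

Step 9
Reactants: 15 AB aldehyde
Product: 17 AB phenol [2,6-bis(benzyloxy)-4-(2,4,6-tris(benzyloxy)phenoxy)phenol], via AB formate 16 (not isolated)
Conditions: mCPBA (1.3 equiv), CH2Cl2, 0 °C; Na2S2O3 wash; then K2CO3 (cat.), MeOH/THF, 0 °C, Ar
Reagents that add atoms: meta-chloroperoxybenzoic acid, OOC(=O)c1cccc(Cl)c1
Why: Baeyer–Villiger/Dakin oxidation of a 2,6-dialkoxy-4-aryloxybenzaldehyde (fast aryl migration) followed by formate methanolysis, which unmasks the next hindered phenol exactly where ring C must be attached.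

Step 10
Reactants: 17 AB phenol; 14 6-bromo-2,3,4-tris(benzyloxy)benzaldehyde
Product: 18 ABC aldehyde [2,3,4-tris(benzyloxy)-6-{2,6-bis(benzyloxy)-4-(2,4,6-tris(benzyloxy)phenoxy)phenoxy}benzaldehyde]
Conditions: CuI (20 mol %), picolinic acid (40 mol %), K3PO4 (2 equiv), DMSO, 100 °C, Ar
Reagents that add atoms: none
Why: Ullmann-type Cu-catalysed O-arylation, where the ortho-formyl group activates the C–Br bond (ortho-carbonyl effect) and the bromide has only one ortho substituent.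

Step 11
Reactants: 18 ABC aldehyde
Product: 20 ABC phenol (OH in place of the CHO of 18), via ABC formate 19 (not isolated)
Conditions: mCPBA (1.2 equiv), CH2Cl2, 0 °C; Na2S2O3 wash; then K2CO3 (cat.), MeOH/THF, 0 °C, Ar
Reagents that add atoms: meta-chloroperoxybenzoic acid, OOC(=O)c1cccc(Cl)c1
Why: Baeyer–Villiger/Dakin oxidation, in which the formyl group flanked by OBn and OAr sits on the most electron-rich ring, so aryl migration is fast; methanolysis then frees the ring-C phenol next to the B–O–C ether.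

Step 12
Reactants: 20 ABC phenol; 9 2,6-bis(benzyloxy)-4-bromobenzaldehyde
Product: 21 ABCD aldehyde (20 O-arylated by a 3,5-bis(benzyloxy)-4-formylphenyl group)
Conditions: CuI (20 mol %), picolinic acid (40 mol %), K3PO4 (2 equiv), DMSO, 100 °C, Ar
Reagents that add atoms: none
Why: Ullmann-type Cu-catalysed O-arylation of the di-ortho-oxygenated ring-C phenoxide with the unhindered, formyl-activated bromide 9.

Step 13
Reactants: 21 ABCD aldehyde
Product: 23 ABCD phenol (OH in place of the CHO of 21), via ABCD formate 22 (not isolated)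
Conditions: mCPBA (1.2 equiv), CH2Cl2, 0 °C; Na2S2O3 wash; then K2CO3 (cat.), MeOH/THF, 0 °C, Ar
Reagents that add atoms: meta-chloroperoxybenzoic acid, OOC(=O)c1cccc(Cl)c1
Why: Baeyer–Villiger/Dakin oxidation as in step 9; the aldehyde reacts much faster with the peracid than the benzyl-protected arene rings do.

Step 14
Reactants: 23 ABCD phenol; 9 2,6-bis(benzyloxy)-4-bromobenzaldehyde
Product: 24 ABCDE aldehyde (23 O-arylated by a 3,5-bis(benzyloxy)-4-formylphenyl group)
Conditions: CuI (20 mol %), picolinic acid (40 mol %), K3PO4 (2 equiv), DMSO, 100 °C, Ar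
Reagents that add atoms: none
Why: Ullmann-type Cu-catalysed O-arylation, the same phenol/bromide pairing as in step 8.

Step 15
Reactants: 24 ABCDE aldehyde
Product: 26 ABCDE phenol (OH in place of the CHO of 24), via ABCDE formate 25 (not isolated)
Conditions: mCPBA (1.2 equiv), CH2Cl2, 0 °C; Na2S2O3 wash; then K2CO3 (cat.), MeOH/THF, 0 °C, Ar
Reagents that add atoms: meta-chloroperoxybenzoic acid, OOC(=O)c1cccc(Cl)c1
Why: Baeyer–Villiger/Dakin oxidation and formate methanolysis as in step 9.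

Step 16
Reactants: 26 ABCDE phenol; 9 2,6-bis(benzyloxy)-4-bromobenzaldehyde
Product: 27 ABCDEF aldehyde (26 O-arylated by a 3,5-bis(benzyloxy)-4-formylphenyl group)
Conditions: CuI (20 mol %), picolinic acid (40 mol %), K3PO4 (2 equiv), DMSO, 100 °C, Ar
Reagents that add atoms: none
Why: Ullmann-type Cu-catalysed O-arylation as in step 8, which installs the last ring.

Step 17
Reactants: 27 ABCDEF aldehyde
Product: 29 ABCDEF phenol (tetradeca-O-benzyl target with free 4-OH on ring F), via ABCDEF formate 28 (not isolated)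
Conditions: mCPBA (1.2 equiv), CH2Cl2, 0 °C; Na2S2O3 wash; then K2CO3 (cat.), MeOH/THF, 0 °C, Ar
Reagents that add atoms: meta-chloroperoxybenzoic acid, OOC(=O)c1cccc(Cl)c1
Why: Baeyer–Villiger/Dakin oxidation, which turns the last formyl group into the central hydroxyl of the 3,4,5-trioxygenated ring F.

Step 18
Reactants: 29 ABCDEF phenol
Product: 30 target hexamer (CNP0270681.0)
Conditions: H2 (3 bar), 20 % Pd(OH)2/C, degassed THF/MeOH 1:1, rt; filtration and evaporation under Ar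
Reagents that add atoms: none
Why: Catalytic hydrogenolysis cleaves all 14 benzylic C–O bonds, while diaryl ether C–O bonds and the arene rings are inert under these conditions; no stereocentre is present.

**Compound list**
1 | phloroglucinol (benzene-1,3,5-triol) | Oc1cc(O)cc(O)c1 | starting material
2 | (2,4,6-trihydroxybenzylidene)dimethyliminium chloride | C[N+](C)=Cc1c(O)cc(O)cc1O.[Cl-] | intermediate
3 | 2,4,6-trihydroxybenzaldehyde | O=Cc1c(O)cc(O)cc1O | intermediate
4 | 2,4,6-tris(benzyloxy)benzaldehyde | O=Cc1c(OCc7ccccc7)cc(OCc7ccccc7)cc1OCc7ccccc7 | intermediate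
5 | 2,4,6-tris(benzyloxy)phenyl formate | O=COc1c(OCc7ccccc7)cc(OCc7ccccc7)cc1OCc7ccccc7 | intermediate
6 | 2,4,6-tris(benzyloxy)phenol | Oc1c(OCc7ccccc7)cc(OCc7ccccc7)cc1OCc7ccccc7 | intermediate
7 | 4-bromo-2,6-difluorobenzaldehyde | O=Cc1c(F)cc(Br)cc1F | starting material
8 | 2-(benzyloxy)-4-bromo-6-fluorobenzaldehyde | O=Cc1c(F)cc(Br)cc1OCc7ccccc7 | intermediate
9 | 2,6-bis(benzyloxy)-4-bromobenzaldehyde | O=Cc1c(OCc7ccccc7)cc(Br)cc1OCc7ccccc7 | intermediate
10 | 5-bromo-1,2,3-trimethoxybenzene | COc1cc(Br)cc(OC)c1OC | starting material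
11 | 1-bromo-2-[chloro(methoxy)methyl]-3,4,5-trimethoxybenzene (racemic) | COC(Cl)c1c(Br)cc(OC)c(OC)c1OC | intermediate
12 | 6-bromo-2,3,4-trimethoxybenzaldehyde | O=Cc1c(Br)cc(OC)c(OC)c1OC | intermediate
13 | 6-bromo-2,3,4-trihydroxybenzaldehyde | O=Cc1c(Br)cc(O)c(O)c1O | intermediate
14 | 6-bromo-2,3,4-tris(benzyloxy)benzaldehyde | O=Cc1c(Br)cc(OCc7ccccc7)c(OCc7ccccc7)c1OCc7ccccc7 | intermediate
15 | AB aldehyde: 2,6-bis(benzyloxy)-4-[2,4,6-tris(benzyloxy)phenoxy]benzaldehyde | c7ccccc7COc1cc(OCc7ccccc7)c(Oc2cc(OCc7ccccc7)c(C=O)c(OCc7ccccc7)c2)c(OCc7ccccc7)c1 | intermediate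
16 | AB formate: 2,6-bis(benzyloxy)-4-[2,4,6-tris(benzyloxy)phenoxy]phenyl formate | c7ccccc7COc1cc(OCc7ccccc7)c(Oc2cc(OCc7ccccc7)c(OC=O)c(OCc7ccccc7)c2)c(OCc7ccccc7)c1 | intermediate
17 | AB phenol: 2,6-bis(benzyloxy)-4-[2,4,6-tris(benzyloxy)phenoxy]phenol | c7ccccc7COc1cc(OCc7ccccc7)c(Oc2cc(OCc7ccccc7)c(O)c(OCc7ccccc7)c2)c(OCc7ccccc7)c1 | intermediate
18 | ABC aldehyde: 2,3,4-tris(benzyloxy)-6-{2,6-bis(benzyloxy)-4-[2,4,6-tris(benzyloxy)phenoxy]phenoxy}benzaldehyde | c7ccccc7COc1cc(OCc7ccccc7)c(Oc2cc(OCc7ccccc7)c(Oc3cc(OCc7ccccc7)c(OCc7ccccc7)c(OCc7ccccc7)c3C=O)c(OCc7ccccc7)c2)c(OCc7ccccc7)c1 | intermediate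
19 | ABC formate: formate ester of phenol 20 (OCHO in place of the CHO of 18) | c7ccccc7COc1cc(OCc7ccccc7)c(Oc2cc(OCc7ccccc7)c(Oc3cc(OCc7ccccc7)c(OCc7ccccc7)c(OCc7ccccc7)c3OC=O)c(OCc7ccccc7)c2)c(OCc7ccccc7)c1 | intermediate
20 | ABC phenol: 2,3,4-tris(benzyloxy)-6-{2,6-bis(benzyloxy)-4-[2,4,6-tris(benzyloxy)phenoxy]phenoxy}phenol | c7ccccc7COc1cc(OCc7ccccc7)c(Oc2cc(OCc7ccccc7)c(Oc3cc(OCc7ccccc7)c(OCc7ccccc7)c(OCc7ccccc7)c3O)c(OCc7ccccc7)c2)c(OCc7ccccc7)c1 | intermediate
21 | ABCD aldehyde: 2,6-bis(benzyloxy)-4-(aryloxy)benzaldehyde whose aryloxy group is phenol 20 minus H | c7ccccc7COc1cc(OCc7ccccc7)c(Oc2cc(OCc7ccccc7)c(Oc3cc(OCc7ccccc7)c(OCc7ccccc7)c(OCc7ccccc7)c3Oc4cc(OCc7ccccc7)c(C=O)c(OCc7ccccc7)c4)c(OCc7ccccc7)c2)c(OCc7ccccc7)c1 | intermediate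
22 | ABCD formate: formate ester of phenol 23 | c7ccccc7COc1cc(OCc7ccccc7)c(Oc2cc(OCc7ccccc7)c(Oc3cc(OCc7ccccc7)c(OCc7ccccc7)c(OCc7ccccc7)c3Oc4cc(OCc7ccccc7)c(OC=O)c(OCc7ccccc7)c4)c(OCc7ccccc7)c2)c(OCc7ccccc7)c1 | intermediate
23 | ABCD phenol: 2,6-bis(benzyloxy)-4-(aryloxy)phenol whose aryloxy group is phenol 20 minus H | c7ccccc7COc1cc(OCc7ccccc7)c(Oc2cc(OCc7ccccc7)c(Oc3cc(OCc7ccccc7)c(OCc7ccccc7)c(OCc7ccccc7)c3Oc4cc(OCc7ccccc7)c(O)c(OCc7ccccc7)c4)c(OCc7ccccc7)c2)c(OCc7ccccc7)c1 | intermediate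
24 | ABCDE aldehyde: 2,6-bis(benzyloxy)-4-(aryloxy)benzaldehyde whose aryloxy group is phenol 23 minus H | c7ccccc7COc1cc(OCc7ccccc7)c(Oc2cc(OCc7ccccc7)c(Oc3cc(OCc7ccccc7)c(OCc7ccccc7)c(OCc7ccccc7)c3Oc4cc(OCc7ccccc7)c(Oc5cc(OCc7ccccc7)c(C=O)c(OCc7ccccc7)c5)c(OCc7ccccc7)c4)c(OCc7ccccc7)c2)c(OCc7ccccc7)c1 | intermediate
25 | ABCDE formate: formate ester of phenol 26 | c7ccccc7COc1cc(OCc7ccccc7)c(Oc2cc(OCc7ccccc7)c(Oc3cc(OCc7ccccc7)c(OCc7ccccc7)c(OCc7ccccc7)c3Oc4cc(OCc7ccccc7)c(Oc5cc(OCc7ccccc7)c(OC=O)c(OCc7ccccc7)c5)c(OCc7ccccc7)c4)c(OCc7ccccc7)c2)c(OCc7ccccc7)c1 | intermediate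
26 | ABCDE phenol: 2,6-bis(benzyloxy)-4-(aryloxy)phenol whose aryloxy group is phenol 23 minus H | c7ccccc7COc1cc(OCc7ccccc7)c(Oc2cc(OCc7ccccc7)c(Oc3cc(OCc7ccccc7)c(OCc7ccccc7)c(OCc7ccccc7)c3Oc4cc(OCc7ccccc7)c(Oc5cc(OCc7ccccc7)c(O)c(OCc7ccccc7)c5)c(OCc7ccccc7)c4)c(OCc7ccccc7)c2)c(OCc7ccccc7)c1 | intermediate
27 | ABCDEF aldehyde: 2,6-bis(benzyloxy)-4-(aryloxy)benzaldehyde whose aryloxy group is phenol 26 minus H | c7ccccc7COc1cc(OCc7ccccc7)c(Oc2cc(OCc7ccccc7)c(Oc3cc(OCc7ccccc7)c(OCc7ccccc7)c(OCc7ccccc7)c3Oc4cc(OCc7ccccc7)c(Oc5cc(OCc7ccccc7)c(Oc6cc(OCc7ccccc7)c(C=O)c(OCc7ccccc7)c6)c(OCc7ccccc7)c5)c(OCc7ccccc7)c4)c(OCc7ccccc7)c2)c(OCc7ccccc7)c1 | intermediate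
28 | ABCDEF formate: formate ester of phenol 29 | c7ccccc7COc1cc(OCc7ccccc7)c(Oc2cc(OCc7ccccc7)c(Oc3cc(OCc7ccccc7)c(OCc7ccccc7)c(OCc7ccccc7)c3Oc4cc(OCc7ccccc7)c(Oc5cc(OCc7ccccc7)c(Oc6cc(OCc7ccccc7)c(OC=O)c(OCc7ccccc7)c6)c(OCc7ccccc7)c5)c(OCc7ccccc7)c4)c(OCc7ccccc7)c2)c(OCc7ccccc7)c1 | intermediate
29 | ABCDEF phenol: the target with all hydroxyls benzylated except the 4-OH of ring F (14 OBn, 1 OH) | c7ccccc7COc1cc(OCc7ccccc7)c(Oc2cc(OCc7ccccc7)c(Oc3cc(OCc7ccccc7)c(OCc7ccccc7)c(OCc7ccccc7)c3Oc4cc(OCc7ccccc7)c(Oc5cc(OCc7ccccc7)c(Oc6cc(OCc7ccccc7)c(O)c(OCc7ccccc7)c6)c(OCc7ccccc7)c5)c(OCc7ccccc7)c4)c(OCc7ccccc7)c2)c(OCc7ccccc7)c1 | intermediate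
30 | target hexamer CNP0270681.0 (achiral) | Oc1cc(O)c(Oc2cc(O)c(Oc3cc(O)c(O)c(O)c3Oc3cc(O)c(Oc4cc(O)c(Oc5cc(O)c(O)c(O)c5)c(O)c4)c(O)c3)c(O)c2)c(O)c1 | target

**Totals**
Total step count: 18.
Longest linear sequence: 14 steps (steps 1, 2, 3, 8, 9, 10, 11, 12, 13, 14, 15, 16, 17, 18).

**Three steps most likely to fail**

Step 10 is the most crowded union: a di-ortho-substituted phenol meets an ortho-substituted bromide on an electron-rich ring. The fallback replaces copper catalysis by a metal-free SNAr on the fluoro analogue of 14; it sets out from 10 and 17 and comes back to the route at 18. Bromide 10 is converted by Br/Li exchange (n-BuLi, THF, −78 °C) into 3,4,5-trimethoxyphenyllithium F1, which is quenched with N-fluorobenzenesulfonimide to give 5-fluoro-1,2,3-trimethoxybenzene F2. Rieche formylation as in step 5 proceeds through the α-chloro ether 1-[chloro(methoxy)methyl]-2-fluoro-4,5,6-trimethoxybenzene F3 and gives 6-fluoro-2,3,4-trimethoxybenzaldehyde F4. BBr3 then gives 6-fluoro-2,3,4-trihydroxybenzaldehyde F5, and BnBr/K2CO3 gives 6-fluoro-2,3,4-tris(benzyloxy)benzaldehyde F6. Heating F6 with 17 and Cs2CO3 in DMSO at 110 °C displaces the fluoride ortho to the formyl group through a Meisenheimer adduct and gives 18.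

Step 12 couples the most hindered phenol of the sequence (20, flanked by OBn and by the bulky B-ring aryloxy group). The fallback builds ring D from a more electrophilic partner in two metal-free substitutions; it sets out from 20 and comes back at 21. Phenol 20 is treated with commercial 2,4,6-trifluorobenzaldehyde (O=Cc1c(F)cc(F)cc1F) and Cs2CO3 in DMF at 0 °C → rt; the crowded phenoxide attacks the unhindered 4-position and gives the 2,6-difluoro-4-(aryloxy)benzaldehyde F7. BnOH/NaH in THF (0 → 40 °C) then replaces both formyl-activated ortho-fluorides, by way of the 2-(benzyloxy)-6-fluoro-4-(aryloxy)benzaldehyde F8, and gives 21.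

Step 18 removes 14 benzyl groups and leaves an air-sensitive pentadecaphenol that is hard to purify. The fallback changes both the cleavage and the isolation; it sets out from 29 and comes back at 30. The benzyl ethers are cleaved non-reductively with BCl3 and pentamethylbenzene (CH2Cl2, −78 °C). The crude polyphenol is acetylated at once (Ac2O, pyridine, cat. DMAP) to the pentadecaacetate of the target F9, which is stable and can be chromatographed. Degassed methanolic HCl under Ar then removes the acetates and gives 30.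

**Further compounds**
F1 | step 10 | 3,4,5-trimethoxyphenyllithium | [Li]c1cc(OC)c(OC)c(OC)c1
F2 | step 10 | 5-fluoro-1,2,3-trimethoxybenzene | COc1cc(F)cc(OC)c1OC
F3 | step 10 | 1-[chloro(methoxy)methyl]-2-fluoro-4,5,6-trimethoxybenzene (racemic) | COC(Cl)c1c(F)cc(OC)c(OC)c1OC
F4 | step 10 | 6-fluoro-2,3,4-trimethoxybenzaldehyde | O=Cc1c(F)cc(OC)c(OC)c1OC
F5 | step 10 | 6-fluoro-2,3,4-trihydroxybenzaldehyde | O=Cc1c(F)cc(O)c(O)c1O
F6 | step 10 | 6-fluoro-2,3,4-tris(benzyloxy)benzaldehyde | O=Cc1c(F)cc(OCc7ccccc7)c(OCc7ccccc7)c1OCc7ccccc7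
F7 | step 12 | 2,6-difluoro-4-(aryloxy)benzaldehyde whose aryloxy group is phenol 20 minus H | c7ccccc7COc1cc(OCc7ccccc7)c(Oc2cc(OCc7ccccc7)c(Oc3cc(OCc7ccccc7)c(OCc7ccccc7)c(OCc7ccccc7)c3Oc4cc(F)c(C=O)c(F)c4)c(OCc7ccccc7)c2)c(OCc7ccccc7)c1
F8 | step 12 | 2-(benzyloxy)-6-fluoro-4-(aryloxy)benzaldehyde whose aryloxy group is phenol 20 minus H | c7ccccc7COc1cc(OCc7ccccc7)c(Oc2cc(OCc7ccccc7)c(Oc3cc(OCc7ccccc7)c(OCc7ccccc7)c(OCc7ccccc7)c3Oc4cc(F)c(C=O)c(OCc7ccccc7)c4)c(OCc7ccccc7)c2)c(OCc7ccccc7)c1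
F9 | step 18 | pentadecaacetate of the target | CC(=O)Oc1cc(OC(C)=O)c(Oc2cc(OC(C)=O)c(Oc3cc(OC(C)=O)c(OC(C)=O)c(OC(C)=O)c3Oc4cc(OC(C)=O)c(Oc5cc(OC(C)=O)c(Oc6cc(OC(C)=O)c(OC(C)=O)c(OC(C)=O)c6)c(OC(C)=O)c5)c(OC(C)=O)c4)c(OC(C)=O)c2)c(OC(C)=O)c1
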